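The route rests on cutting the trans-fused five-membered lactone (O–C6, C7–C11, C12) that sits beside the C4=C5 bond of the ten-membered ring: it is the 1,2-adduct of a carboxy(alkoxycarbonyl)methyl radical across C6=C7 of a C4=C5–C6=C7 ring diene. One oxidative radical annulation with tert-butyl hydrogen malonate and Mn(OAc)3 forms C7–C11 and O–C6, closes the lactone and sets C6 and C7 (C11 transiently) while C4=C5 stays Z. The precursor is a (4Z,6E)-cyclodecadienone bearing the C8 isovalerate and the C10 triethylsilyl ether, built from (R)-citramalic acid, trimethylsilylacetylene and propargyl alcohol and closed by Stille coupling at C5–C6; two further steps give the α-methylene lactone.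

Key step: step 13

Remark (labels): C1–C15 are the germacrane-type labels of the target: ring C1–C10 (C1 ketone, C4=C5, C8 ester, C10 carbinol), lactone O–C6 and C7–C11–C12, C13 the exocyclic methylene, C14 and C15 the methyls on C10 and C4.

Remark (carbon sources): C1, C8, C9, C10 and C14 come from citramalic acid, C6 and C7 from trimethylsilylacetylene, C3–C5 from propargyl alcohol, C15 from MeMgBr, C2 from MeLi, C11 and C12 from the malonate, C13 from formaldehyde, and the ester from isovaleric anhydride.

Remark (assumption): the γ-hydroxy methyl ketones of steps 5–7 are taken to equilibrate freely with their five-membered cyclic hemiketals and are drawn as the open forms.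

Step 1
Reactants: 1 (R)-citramalic acid
Product: 2 2-[(4R)-2,2,4-trimethyl-5-oxo-1,3-dioxolan-4-yl]acetic acid
Conditions: Me2C(OMe)2, TsOH·H2O (cat.), rt
Reagents that add atoms: 2,2-dimethoxypropane, COC(C)(C)OC
Why: Acid-catalysed acetal exchange (acetonide formation) ties only the α-hydroxy acid into a five-membered dioxolanone, which sets the two carboxyl groups apart and leaves the chiral-pool quaternary center (later C10, R) untouched.

Step 2
Reactants: 2 acetonide acid; 3 trimethylsilylacetylene
Product: 5 (5R)-2,2,5-trimethyl-5-[2-oxo-4-(trimethylsilyl)but-3-yn-1-yl]-1,3-dioxolan-4-one, via acid chloride 4 (not isolated)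
Conditions: (COCl)2, DMF (cat.), CH2Cl2, 0 °C to rt; then 3, PdCl2(PPh3)2 (2 mol%), CuI (4 mol%), Et3N (1.1 equiv), THF, rt
Reagents that add atoms: oxalyl chloride, O=C(Cl)C(=O)Cl (chlorine of intermediate 4)
Why: Vilsmeier-type chlorination gives the acid chloride and the Pd/Cu-catalysed acyl Sonogashira coupling then forms the C7–C8 bond under near-neutral conditions that should leave the dioxolanone closed.

Step 3
Reactants: 5 silyl ynone
Product: 7 (3R,5R)-3-hydroxy-3-methyl-5-[(trimethylsilyl)ethynyl]oxolan-2-one, via propargylic alcohol 6 (not isolated)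
Conditions: Ru[(R,R)-TsDPEN](p-cymene) (1 mol%), i-PrOH, rt; then TsOH·H2O (5 mol%), CH2Cl2, rt
Reagents that add atoms: none
Why: Noyori asymmetric transfer hydrogenation of an alkynyl ketone is catalyst-controlled and the (R,R)-complex should deliver hydride to give the (R)-propargylic alcohol (C8, alkynyl as the large group), after which acid-catalysed attack of this hydroxyl on the activated dioxolanone carbonyl expels acetone and closes the γ-lactone.

Step 4
Reactants: 7 hydroxy lactone
Product: 8 (3R,5R)-3-methyl-3-(triethylsilyloxy)-5-[(trimethylsilyl)ethynyl]oxolan-2-one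
Conditions: Et3SiOTf, 2,6-lutidine, CH2Cl2, −78 to 0 °C
Reagents that add atoms: triethylsilyl triflate, CC[Si](CC)(CC)OS(=O)(=O)C(F)(F)F
Why: Silylation of a hindered tertiary alcohol with the silyl triflate and 2,6-lutidine is standard and leaves the lactone and the alkynylsilane alone.

Step 5
Reactants: 8 silyloxy lactone
Product: 9 (3R,5R)-5-hydroxy-3-methyl-3-(triethylsilyloxy)-7-(trimethylsilyl)hept-6-yn-2-one
Conditions: MeLi (1.15 equiv), THF, −78 °C; aq. NH4Cl at −78 °C
Reagents that add atoms: methyllithium, [Li]C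
Why: Mono-addition of MeLi to a γ-lactone at −78 °C stops at the lithium hemiketal alkoxide, because the α-carbon is quaternary (no enolisation, hindered second attack), and protonation releases the methyl ketone, which supplies C2.

Step 6
Reactants: 9 silylalkynyl hydroxy ketone
Product: 10 (3R,5R)-5-hydroxy-3-methyl-3-(triethylsilyloxy)hept-6-yn-2-one
Conditions: AgNO3 (10 mol%), acetone/H2O, rt
Reagents that add atoms: none
Why: Silver-catalysed protiodesilylation cleaves only the alkynyl C–Si bond through the silver acetylide under neutral aqueous conditions that should spare the tertiary silyl ether.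

Step 7
Reactants: 10 terminal alkyne
Product: 11 (3R,5R,6E)-5-hydroxy-3-methyl-7-(tributylstannyl)-3-(triethylsilyloxy)hept-6-en-2-one
Conditions: Bu3SnH (1.1 equiv), Pd2(dba)3 (1 mol%), Cy3P·HBF4 (4 mol%), i-Pr2NEt (8 mol%), CH2Cl2, 0 °C
Reagents that add atoms: tributyltin hydride, CCCC[SnH](CCCC)CCCC
Why: Palladium-catalysed syn-hydrostannation of the terminal alkyne with a bulky phosphine should place tin on the terminal carbon and give the E alkenylstannane, and it is run on the free propargylic alcohol before any allylic ester or alkenyl iodide is present.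

Step 8
Reactants: 11 stannyl hydroxy ketone
Product: 12 (1E,3R,5R)-5-methyl-6-oxo-1-(tributylstannyl)-5-(triethylsilyloxy)hept-1-en-3-yl 3-methylbutanoate
Conditions: isovaleric anhydride, Et3N, DMAP (cat.), CH2Cl2, 0 °C to rt
Reagents that add atoms: isovaleric anhydride, CC(C)CC(=O)OC(=O)CC(C)C
Why: DMAP-catalysed acylation takes the secondary allylic hydroxyl of the open-chain tautomer, the tertiary hemiketal hydroxyl of the ring tautomer being too hindered, so that ring–chain equilibration should funnel the material into the keto ester without acid that could protodestannylate.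

Step 9
Reactants: 13 propargyl alcohol
Product: 15 (Z)-3-iodo-2-methylprop-2-en-1-ol, via alkenylmagnesium alkoxide 14 (not isolated)
Conditions: MeMgBr (2.5 equiv), CuI (10 mol%), THF, −10 °C to rt; then I2, −78 to 0 °C; aq. NH4Cl
Reagents that add atoms: methylmagnesium bromide, C[Mg]Br; iodine, II
Why: Copper-catalysed anti-carbomagnesiation of the magnesium propargyl alkoxide is directed by the alkoxide to give the five-membered alkenylmagnesium chelate, and iodinolysis with retention fixes the Z geometry (CH2O and I cis) and supplies C15.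

Step 10
Reactants: 15 (Z)-iodo alcohol
Product: 16 (Z)-3-bromo-1-iodo-2-methylprop-1-ene
Conditions: CBr4, PPh3, CH2Cl2, 0 °C
Reagents that add atoms: carbon tetrabromide, BrC(Br)(Br)Br
Why: Appel bromination converts the primary allylic alcohol into the bromide without touching the alkenyl iodide or its geometry.

Step 11
Reactants: 12 stannyl keto ester; 16 (Z)-allylic bromide
Product: 18 (1E,3R,5R,9Z)-10-iodo-5,9-dimethyl-6-oxo-1-(tributylstannyl)-5-(triethylsilyloxy)deca-1,9-dien-3-yl 3-methylbutanoate, via lithium enolate 17 (not isolated)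
Conditions: LiN(SiMe3)2 (1.05 equiv), THF, −78 °C; then 16 (1.5 equiv), DMPU, −78 to −40 °C
Reagents that add atoms: lithium bis(trimethylsilyl)amide, [Li]N([Si](C)(C)C)[Si](C)(C)C (lithium of intermediate 17)
Why: Deprotonation with LiN(SiMe3)2 at −78 °C should occur at the methyl group of the ketone (its only enolisable side and markedly more acidic than the ester α-CH2), and SN2 alkylation of the lithium enolate by the reactive allylic bromide forms C2–C3.

Step 12
Reactants: 18 iodo stannane
Product: 19 (4Z,6E,8R,10R)-4,10-dimethyl-8-(3-methylbutanoyloxy)-10-(triethylsilyloxy)cyclodeca-4,6-dien-1-one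
Conditions: Pd2(dba)3 (10 mol%), AsPh3 (80 mol%), DMF, 0.002 M (syringe-pump addition), 40 °C
Reagents that add atoms: none
Why: Intramolecular Stille coupling with the AsPh3-ligated zerovalent palladium catalyst at high dilution joins C5 and C6 with retention at both alkenes, which gives the (4Z,6E)-diene within the ten-membered ring.

Step 13
Reactants: 19 cyclodecadienone; 20 tert-butyl hydrogen malonate
Product: 21 tert-butyl (3S,3aR,4R,6R,10Z,11aR)-6,10-dimethyl-4-(3-methylbutanoyloxy)-2,7-dioxo-6-(triethylsilyloxy)-2,3,3a,4,5,6,7,8,9,11a-decahydrocyclodeca[b]furan-3-carboxylate (germacrane labels: 6R,7R,8R,10R,11S; 4Z)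
Conditions: 20 (3 equiv), Mn(OAc)3·2H2O (2.5 equiv), KOAc (5 equiv), AcOH, 40 °C, Ar
Reagents that add atoms: none
Why: Mn(OAc)3 forms the manganese enolate of the half-ester and oxidises it to the electrophilic radical ·CH(CO2t-Bu)CO2H, which adds to C7 of the C4=C5–C6=C7 diene to leave a C4–C5–C6 allylic radical; a second Mn(OAc)3 oxidises this to the allyl cation (or its manganese-bound equivalent), which the pendant carboxylate captures at C6. This is the known oxidative radical lactone annulation of alkenes and 1,3-dienes with malonic half-esters mediated by trivalent manganese. The C7–C11 bond forms intermolecularly and the lactone ring then closes by 5-exo attack of the carboxylate oxygen on C6, attack at C4 being ruled out because it would need a seven-membered ring. C7 should be set by approach of the radical to the outer face of the E C6=C7 bond, anti to the C8–C9 ring bond with the C8–O bond near the alkene plane (inside-alkoxy arrangement); C6 by delivery of the tethered carboxylate to that same face before the allylic system can rotate, so that the E geometry is translated into the trans ring fusion; C11 is an epimerisable malonate-type center that should settle trans to C8 and is erased later. The step needs attack at C7 in preference to C4, retention of the 4Z geometry and oxidation of the half-ester in preference to the C2 position of the ketone, which the hindered trisubstituted C4 terminus, the configurational stability of the allylic intermediate held in the ring and the far easier enolisation of the 1,3-dicarbonyl acid at 40 °C should secure.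

Step 14
Reactants: 21 tert-butyl ester lactone
Product: 22 (3R,3aR,4R,6R,10Z,11aR)-6-hydroxy-6,10-dimethyl-4-(3-methylbutanoyloxy)-2,7-dioxo-2,3,3a,4,5,6,7,8,9,11a-decahydrocyclodeca[b]furan-3-carboxylic acid
Conditions: TFA/CH2Cl2 (1:2), 0 °C to rt; aqueous work-up
Reagents that add atoms: none
Why: TFA cleaves the tert-butyl ester by loss of 2-methylpropene and the tertiary silyl ether by protodesilylation in one operation, conditions under which the lactone, the isovalerate and the α-ketol should survive.

Step 15
Reactants: 22 α-carboxy lactone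
Product: 24 (3aR,4R,6R,10Z,11aR)-6-hydroxy-6,10-dimethyl-3-methylidene-2,7-dioxo-2,3,3a,4,5,6,7,8,9,11a-decahydrocyclodeca[b]furan-4-yl 3-methylbutanoate (the target), via Mannich base 23 (not isolated)
Conditions: 37% aq. CH2O, Et2NH, rt; then NaOAc, AcOH, 60 °C
Reagents that add atoms: formaldehyde, C=O; diethylamine, CCNCC (nitrogen of intermediate 23)
Why: The Mannich reaction of the α-carboxy lactone with formaldehyde and Et2NH followed by decarboxylative elimination of the amine (decarboxylative Mannich methylenation) should install C11=C13 without lactone enolate chemistry and erase the C11 stereocenter.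

Compound list

1 | (R)-citramalic acid, (2R)-2-hydroxy-2-methylbutanedioic acid | OC(=O)[C@](C)(O)CC(=O)O | starting material
2 | 2-[(4R)-2,2,4-trimethyl-5-oxo-1,3-dioxolan-4-yl]acetic acid | CC1(C)OC(=O)[C@@](C)(CC(=O)O)O1 | intermediate
3 | trimethylsilylacetylene | C#C[Si](C)(C)C | starting material
4 | 2-[(4R)-2,2,4-trimethyl-5-oxo-1,3-dioxolan-4-yl]acetyl chloride | CC1(C)OC(=O)[C@@](C)(CC(=O)Cl)O1 | intermediate (not isolated)
5 | (5R)-2,2,5-trimethyl-5-[2-oxo-4-(trimethylsilyl)but-3-yn-1-yl]-1,3-dioxolan-4-one | CC1(C)OC(=O)[C@@](C)(CC(=O)C#C[Si](C)(C)C)O1 | intermediate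
6 | (5R)-5-[(2R)-2-hydroxy-4-(trimethylsilyl)but-3-yn-1-yl]-2,2,5-trimethyl-1,3-dioxolan-4-one | CC1(C)OC(=O)[C@@](C)(C[C@@H](O)C#C[Si](C)(C)C)O1 | intermediate (not isolated)
7 | (3R,5R)-3-hydroxy-3-methyl-5-[(trimethylsilyl)ethynyl]oxolan-2-one | C[Si](C)(C)C#C[C@H]1C[C@@](C)(O)C(=O)O1 | intermediate
8 | (3R,5R)-3-methyl-3-(triethylsilyloxy)-5-[(trimethylsilyl)ethynyl]oxolan-2-one | C[Si](C)(C)C#C[C@H]1C[C@@](C)(O[Si](CC)(CC)CC)C(=O)O1 | intermediate
9 | (3R,5R)-5-hydroxy-3-methyl-3-(triethylsilyloxy)-7-(trimethylsilyl)hept-6-yn-2-one | C[Si](C)(C)C#C[C@H](O)C[C@@](C)(O[Si](CC)(CC)CC)C(C)=O | intermediate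
10 | (3R,5R)-5-hydroxy-3-methyl-3-(triethylsilyloxy)hept-6-yn-2-one | C#C[C@H](O)C[C@@](C)(O[Si](CC)(CC)CC)C(C)=O | intermediate
11 | (3R,5R,6E)-5-hydroxy-3-methyl-7-(tributylstannyl)-3-(triethylsilyloxy)hept-6-en-2-one | CCCC[Sn](CCCC)(CCCC)/C=C/[C@H](O)C[C@@](C)(O[Si](CC)(CC)CC)C(C)=O | intermediate
12 | (1E,3R,5R)-5-methyl-6-oxo-1-(tributylstannyl)-5-(triethylsilyloxy)hept-1-en-3-yl 3-methylbutanoate | CCCC[Sn](CCCC)(CCCC)/C=C/[C@H](OC(=O)CC(C)C)C[C@@](C)(O[Si](CC)(CC)CC)C(C)=O | intermediate
13 | propargyl alcohol | C#CCO | starting material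
14 | bromomagnesium (Z)-3-(bromomagnesio)-2-methylprop-2-en-1-olate | Br[Mg]OC/C(C)=C\[Mg]Br | intermediate (not isolated)
15 | (Z)-3-iodo-2-methylprop-2-en-1-ol | OC/C(C)=C\I | intermediate
16 | (Z)-3-bromo-1-iodo-2-methylprop-1-ene | BrC/C(C)=C\I | intermediate
17 | lithium enolate of 12 (C1–O–Li, C1=C2) | [Li]OC(=C)[C@](C)(O[Si](CC)(CC)CC)C[C@@H](OC(=O)CC(C)C)/C=C/[Sn](CCCC)(CCCC)CCCC | intermediate (not isolated)
18 | (1E,3R,5R,9Z)-10-iodo-5,9-dimethyl-6-oxo-1-(tributylstannyl)-5-(triethylsilyloxy)deca-1,9-dien-3-yl 3-methylbutanoate | CCCC[Sn](CCCC)(CCCC)/C=C/[C@H](OC(=O)CC(C)C)C[C@@](C)(O[Si](CC)(CC)CC)C(=O)CC/C(C)=C\I | intermediate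
19 | (4Z,6E,8R,10R)-4,10-dimethyl-8-(3-methylbutanoyloxy)-10-(triethylsilyloxy)cyclodeca-4,6-dien-1-one | CC(C)CC(=O)O[C@@H]1C[C@@](C)(O[Si](CC)(CC)CC)C(=O)CC/C(C)=C\C=C\1 | intermediate
20 | tert-butyl hydrogen malonate | CC(C)(C)OC(=O)CC(=O)O | starting material
21 | tert-butyl (3S,3aR,4R,6R,10Z,11aR)-6,10-dimethyl-4-(3-methylbutanoyloxy)-2,7-dioxo-6-(triethylsilyloxy)-2,3,3a,4,5,6,7,8,9,11a-decahydrocyclodeca[b]furan-3-carboxylate | CC(C)(C)OC(=O)[C@@H]1C(=O)O[C@@H]2/C=C(/C)CCC(=O)[C@](C)(O[Si](CC)(CC)CC)C[C@@H](OC(=O)CC(C)C)[C@@H]12 | intermediate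
22 | (3R,3aR,4R,6R,10Z,11aR)-6-hydroxy-6,10-dimethyl-4-(3-methylbutanoyloxy)-2,7-dioxo-2,3,3a,4,5,6,7,8,9,11a-decahydrocyclodeca[b]furan-3-carboxylic acid | OC(=O)[C@@H]1C(=O)O[C@@H]2/C=C(/C)CCC(=O)[C@](C)(O)C[C@@H](OC(=O)CC(C)C)[C@@H]12 | intermediate
23 | C11 diethylaminomethyl Mannich base of 22 (C11 configuration undefined) | CCN(CC)CC1(C(=O)O)C(=O)O[C@@H]2/C=C(/C)CCC(=O)[C@](C)(O)C[C@@H](OC(=O)CC(C)C)[C@@H]12 | intermediate (not isolated)
24 | (3aR,4R,6R,10Z,11aR)-6-hydroxy-6,10-dimethyl-3-methylidene-2,7-dioxo-2,3,3a,4,5,6,7,8,9,11a-decahydrocyclodeca[b]furan-4-yl 3-methylbutanoate | C=C1C(=O)O[C@@H]2/C=C(/C)CCC(=O)[C@](C)(O)C[C@@H](OC(=O)CC(C)C)[C@@H]12 | target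

Total step count: 15. Longest linear sequence: 13 steps (steps 1–8 and 11–15).

Steps most likely to fail

Step 13 (lactone annulation). The radical may enter C6=C7 on the wrong face or add at C4, the allylic intermediate may be trapped by acetate or lose its Z geometry, Mn(OAc)3 may oxidise the C2 position of the ketone, and warm acetic acid may strip the silyl ether. The fallback sets out from 19 and returns at 22, replacing the oxidative annulation by a redox-neutral atom-transfer sequence. Visible-light Kharasch-type addition of purchased di-tert-butyl bromomalonate (Ru(bpy)3Cl2, LiBr, DMF/H2O, blue LED) across the diene should give the C7-malonyl allylic bromide adduct F1. TFA/CH2Cl2 then cleaves both tert-butyl esters and the silyl ether and lets one carboxyl group displace the allylic bromide at C6 (ionisation, 5-exo capture, thermodynamic trans fusion), giving 22 directly. The facial preference at C7 stays substrate-controlled in this variant.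

Step 12 (Stille macrocyclisation). Strain in the twisted ten-membered diene may slow the ring-forming reductive elimination, so that oligomerisation, homocoupling or protodestannylation take over. The fallback sets out from 12 and returns at 19 by inverting the order of bond formation. Intermolecular Stille coupling of 12 with 15 (Pd2(dba)3, AsPh3, CuI, DMF) gives the open-chain dienol F2, and Appel bromination (CBr4, PPh3) gives the dienyl bromide F3. The ring is then closed at C2–C3 by intramolecular alkylation of the methyl ketone enolate (LiN(SiMe3)2, THF, slow addition at high dilution).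

Step 11 (enolate alkylation). Deprotonation or acyl transfer at the isovalerate, proton exchange between enolate and product leading to dialkylation, or sluggish alkylation may erode the step. The fallback sets out from 11 and returns at 18, keeping C8–O as a silyl ether during the alkylation so that the ketone is the only enolisable carbonyl. Et3SiCl/imidazole gives the bis-silyl ether F4, and LiN(i-Pr)2 followed by 16 gives the alkylated ketone F5. PPTS/MeOH at 0 °C removes only the secondary allylic silyl ether to give the alcohol F6, and acylation as in step 8 gives 18.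

Further compounds

F1 | step 13 | di-tert-butyl 2-[(4Z,7R,8R,10R)-6-bromo-4,10-dimethyl-8-(3-methylbutanoyloxy)-1-oxo-10-(triethylsilyloxy)cyclodec-4-en-7-yl]propanedioate (ring locants as in 19, C6 epimers) | CC(C)CC(=O)O[C@@H]1C[C@@](C)(O[Si](CC)(CC)CC)C(=O)CC/C(C)=C\C(Br)[C@@H]1C(C(=O)OC(C)(C)C)C(=O)OC(C)(C)C
F2 | step 12 | (2Z,4E,6R,8R)-1-hydroxy-2,8-dimethyl-9-oxo-8-(triethylsilyloxy)deca-2,4-dien-6-yl 3-methylbutanoate | OC/C(C)=C\C=C\[C@H](OC(=O)CC(C)C)C[C@@](C)(O[Si](CC)(CC)CC)C(C)=O
F3 | step 12 | (2Z,4E,6R,8R)-1-bromo-2,8-dimethyl-9-oxo-8-(triethylsilyloxy)deca-2,4-dien-6-yl 3-methylbutanoate | BrC/C(C)=C\C=C\[C@H](OC(=O)CC(C)C)C[C@@](C)(O[Si](CC)(CC)CC)C(C)=O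
F4 | step 11 | (3R,5R,6E)-3-methyl-7-(tributylstannyl)-3,5-bis(triethylsilyloxy)hept-6-en-2-one | CCCC[Sn](CCCC)(CCCC)/C=C/[C@H](O[Si](CC)(CC)CC)C[C@@](C)(O[Si](CC)(CC)CC)C(C)=O
F5 | step 11 | (1Z,6R,8R,9E)-1-iodo-2,6-dimethyl-10-(tributylstannyl)-6,8-bis(triethylsilyloxy)deca-1,9-dien-5-one | CCCC[Sn](CCCC)(CCCC)/C=C/[C@H](O[Si](CC)(CC)CC)C[C@@](C)(O[Si](CC)(CC)CC)C(=O)CC/C(C)=C\I
F6 | step 11 | (1Z,6R,8R,9E)-8-hydroxy-1-iodo-2,6-dimethyl-10-(tributylstannyl)-6-(triethylsilyloxy)deca-1,9-dien-5-one | CCCC[Sn](CCCC)(CCCC)/C=C/[C@H](O)C[C@@](C)(O[Si](CC)(CC)CC)C(=O)CC/C(C)=C\I
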